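The east run cannot have gone on as it began. At 0.0175 M/d, its pace of substrate loss between 0.833 d and 2.08 d, the 5.00 d of the last reading would use 0.0875 M of substrate, more than the 0.0627 M of reagent charged, if each substrate takes one reagent.

| setting | east | flask |
|---|---|---|
| substrate | 0.13 M | 0.066 M |
| reagent | 0.0627 M | 0.0627 M |
| free catalyst | 66 µM | 66 µM |
| remark | run made earlier |  |
| time |  | 15 d |

- east (time / d: substrate / %, target / %): 0.333: 95.3, 3.4; 0.833: 87.6, 5.4; 2.08: 70.8, 7.2; 5.00: 51.4, 2.6

(scatter of a reading: 0.5 percentage points)

- the reaction counts as stopped when no species that holds the substrate changes by six tenths of a point or more over the second half of the time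

* the state of affairs at 15 d: stopped, and by what, or still going (the reagent has run out first / no working catalyst is left / it is still moving / all of the substrate has reacted / forward and back rates have come level)
* conversion of substrate at 15 d
* amount of target at 15 d, in percent of the substrate charged

Two east numbers seem to clash: after 2.08 d the pace drops to 0.00864 M/d, about half of what it was, yet 70.8 % of the substrate stood at 2.08 d. I reckon a reagent ceiling, charged reagent over charged substrate, which treats reagent as the limiting reagent. For the east run it is 48.2 %, and the last reading shows 48.6 % lost, so that reading stands at the ceiling as far as a scatter of 0.5 percentage points can show.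

For the flask the ceiling is 95.0 %. Early east pace eased from 0.0194 M/d to 0.0175 M/d, so as a rough estimate I freeze it. At half of 0.0175 M/d, matching the flask's smaller substrate charge, I reckon the reagent in the flask lasts 7.16 d, less than half the time. On that frozen pace I expect the flask stopped at its ceiling.

The forecast differs: it is still moving, conversion 93 % (89 % to 95 %), target 0.5 % (0 % to 1.3 %), since “substrate still changes during the second half”.

The flask gives: the reagent has run out first, with 0 % of it left, conversion 95.0 %, target 4.15 %.

    reagent + free catalyst → catalyst intermediate A (k = 3150 /M/h)
    catalyst intermediate A → released group + catalyst intermediate B (k = 176 /h)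
    substrate + catalyst intermediate B → catalyst intermediate C (k = 4780 /M/h)
    catalyst intermediate C ⇌ catalyst intermediate D (K = 0.122, k = 170 /h)
    catalyst intermediate D → free catalyst + target (k = 141 /h)
    target ⇌ isomer of the product (K = 21.9, k = 0.0959 /h)

In the flask, reagent entered the cycle while it lasted, 56.6 % of its charge standing at 1.50 d beside 58.8 % of the substrate, and by 7.50 d reagent stood at 0 %, substrate at 5.00 %, target at 4.15 % and isomer of the product at 90.8 %, conversion having reached the ceiling of 95.0 %. The same flask charged with 0.17 M of substrate has a ceiling of 36.9 %, and at 15.0 d, with reagent at 0 %, it stands at a conversion of 36.9 %.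

The earlier runs and the new flask stem from a simulated flask for an exercise; scatter was added.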